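The numbers in the tables come from a simulation with constants of no real substance; scatter was added.

The leftover in the grey run started me: at 10.0 d the substrate read 80.2% and the target 9.7%, so 10.1% of the charge was in neither. Target found divided by substrate lost came to 0.490. I called this the target share, a selectivity, whose zero is no target found; grey stood at half, an even split between target and the rest.

| setting | ochre | grey | east | north-east | south | west |
|---|---|---|---|---|---|---|
| substrate | 0.20 M | 0.20 M | 0.20 M | 0.20 M | 0.20 M | 0.20 M |
| coupling partner | 0.13 M | 0.29 M | 0.190 M | 0.190 M | 0.190 M | 0.190 M |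
| catalyst | 3.4 mM | 3.4 mM | 3.4 mM | 3.4 mM | 3.4 mM | 3.4 mM |
| temperature | −30 °C | 0 °C | 25 °C | −25 °C | 0 °C |  |
| remark | run made earlier | run made earlier |  |  |  | at −25 °C until 40 h, from then on at 25 °C |
| time |  |  | 2.5 d | 2.5 d | 2.5 d | 2.5 d |

- ochre (time / d: target / %, substrate / %): 8.00: 0.4, 99.7; 15.0: 1.2, 98.9; 25.0: 0.3, 99.3; 30.0: 0.3, 99.1; 40.0: 1.6, 98.7; 50.0: 1.7, 97.9
- grey (time / d: target / %, substrate / %): 0.625: 0.1, 98.1; 2.00: 3.5, 96.2; 4.00: 6.4, 91.4; 6.00: 7.5, 88.1; 8.00: 8.7, 84.6; 10.0: 9.7, 80.2

(scatter of a reading: 0.5 percentage points)

- the best flask by amount of target, in percent of the substrate charged; "all alike" if 1.5 percentage points covers them all (east / north-east / south / west / all alike)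
- amount of target at the end, in percent of the substrate charged, east
- amount of target at the end, in percent of the substrate charged, north-east
- amount of target at the end, in percent of the substrate charged, south
- amount of target at the end, in percent of the substrate charged, west

For east I needed the substrate lost. I assumed first-order loss, blind to the coupling partner, although ochre and grey differ in it. The last readings gave 0.0221 d⁻¹ at 0 °C and 4.24 × 10⁻⁴ d⁻¹ at −30 °C, so an apparent activation energy of 72.7 kJ mol⁻¹, resting on an ochre loss of 2.10% against a scatter of 0.5 percentage points. Carried to 25 °C, that meant 0.323 d⁻¹ and 55.5% lost in east.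

That loss was my loose ceiling. The share had fallen along grey from 0.921 at 2.00 d, so if it kept falling, holding it at its last value gave a tighter ceiling, 27.2%. My loose floor was grey's last target, 9.7%, with no gain after it. Letting the further loss yield target at grey's late rate of 0.278 per unit lost raised the floor to 19.6%, though c(coupling partner) was 0.190 M in east against 0.29 M in grey. West, warm for 20.0 h, should lose 23.6%, less than east, and so hold about 11.6%.

The forecast also named east, with 6% there, 0.3% in north-east, 2.9% in south and 4.8% in west; its words were “East then sits near a quasi-steady level”. That value for east lay below my floor.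

East gave 24.5%, inside the bracket, and was best, with 0.0732% in north-east, 3.78% in south and 13.3% in west.

    substrate + catalyst → catalyst + intermediate (k = 4.00 M⁻¹ h⁻¹, Ea = 73.0 kJ mol⁻¹)
    coupling partner + catalyst + intermediate → catalyst + target (k = 470 M⁻² h⁻¹, Ea = 37.0 kJ mol⁻¹)
    coupling partner + target → over-reaction product (k = 0.280 M⁻¹ h⁻¹, Ea = 68.0 kJ mol⁻¹)
    (constants at 25 °C)

East had not come to rest at 2.50 d: substrate stood at 44.2%, coupling partner at 23.2% of its charge, and the target share was 0.440. In west, the share had promised 11.6% against the 13.3% found. Ten times the time still changed east: at 25.0 d substrate was down to 0.0286%, over-reaction product stood at 31.5% and intermediate at 36.5%, and target had risen to 32.0%, which put the target share at 0.320.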